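Everything rests on the γ,δ-unsaturated ketone hidden in the cyclopentanone ring. It consists of the bridging C=O, the bridgehead CH next to it and the CH that carries the isopropenyl group, which lies syn to that carbonyl. This is the retron of a Claisen rearrangement. The five-membered ring is therefore made by contraction of a seven-membered cyclic allyl vinyl ether, generated in the flask from a (Z)-allylic alcohol and the ketone beside the quaternary carbon. One operation forms the C–C bond, the last two stereocentres, the bicyclo[3.2.1]octane-3,8-dione and the isopropenyl group. Its precursor, a benzo-bridged 1,4-diketone, comes from an enantioselective quinone Diels–Alder reaction and an intramolecular α-arylation.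

Key step: step 12

Assumption: the (R,R)-TADDOL titanium complex of step 8 is taken to shield the quinone face that leads to the drawn enantiomer. If the sense of induction is the opposite, the equally available (S,S)-ligand is used.

Step 1
Reactants: 1 2-allyl-6-methoxyphenol; 2 methacryloyl chloride
Product: 3 2-allyl-6-methoxyphenyl methacrylate
Conditions: Et3N, DMAP (cat.), CH2Cl2, 0 °C to rt
Reagents that add atoms: none
Why: Schotten–Baumann-type O-acylation of the phenol installs the second alkene and, as the ester carbon, the later oxygen-bearing CH2 of the allylic alcohol; no stereocentre is formed.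

Step 2
Reactants: 3 2-allyl-6-methoxyphenyl methacrylate
Product: 4 9-methoxy-3-methyl-1-benzoxepin-2(5H)-one
Conditions: second-generation Hoveyda–Grubbs catalyst (5 mol %), 1,4-benzoquinone (10 mol %), toluene (5 mM), 100 °C
Reagents that add atoms: none
Why: Ring-closing olefin metathesis of the allyl and methacrylate alkenes closes a seven-membered lactone in which the new trisubstituted alkene can only be (Z), so the ring fixes the geometry needed in step 12.

Step 3
Reactants: 4 9-methoxy-3-methyl-1-benzoxepin-2(5H)-one
Product: 5 2-[(2Z)-4-hydroxy-3-methylbut-2-en-1-yl]-6-methoxyphenol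
Conditions: i-Bu2AlH (4 equiv), CH2Cl2, −78 to 0 °C; aq. potassium sodium tartrate
Reagents that add atoms: none
Why: 1,2-Reduction of the unsaturated aryl ester by the aluminium hydride opens the lactone to the phenol and the (Z)-allylic alcohol without touching the alkene geometry.

Step 4
Reactants: 5 2-[(2Z)-4-hydroxy-3-methylbut-2-en-1-yl]-6-methoxyphenol
Product: 6 2-[(2Z)-4-hydroxy-3-methylbut-2-en-1-yl]-6-methoxy-1,4-benzoquinone
Conditions: Co(salen) (10 mol %), O2 (1 atm), MeCN, rt
Reagents that add atoms: dioxygen, O=O
Why: Cobalt–salen-catalysed aerobic oxidation of a 2,6-disubstituted phenol with a free para position gives the para-quinone, and the primary alcohol and the alkene are inert under these conditions.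

Step 5
Reactants: 6 2-[(2Z)-4-hydroxy-3-methylbut-2-en-1-yl]-6-methoxy-1,4-benzoquinone
Product: 7 2-[(2Z)-4-(tert-butyldimethylsilyloxy)-3-methylbut-2-en-1-yl]-6-methoxy-1,4-benzoquinone
Conditions: t-BuMe2SiOTf, 2,6-lutidine, CH2Cl2, −78 °C
Reagents that add atoms: tert-butyldimethylsilyl triflate, CC(C)(C)[Si](C)(C)OS(=O)(=O)C(F)(F)F
Why: O-Silylation with a silyl triflate and a non-nucleophilic pyridine base masks the alcohol against the Lewis acid of step 8 without amine addition to the quinone.

Step 6
Reactants: 8 2-bromo-1,4-dimethoxybenzene
Product: 10 2-bromo-3,6-dimethoxybenzaldehyde, via aryllithium 9 (not isolated)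
Conditions: LiN(i-Pr)2, THF, −78 °C; DMF, −78 °C; aq. HCl
Reagents that add atoms: N,N-dimethylformamide, CN(C)C=O
Why: Directed ortho-lithiation takes place at the most acidic C–H, flanked by bromine and methoxy, and formylation of aryllithium 9 at −78 °C outruns loss of LiBr to the aryne.

Step 7
Reactants: 10 2-bromo-3,6-dimethoxybenzaldehyde; 11 diethyl (2-methylallyl)phosphonate
Product: 12 (E)-1-(2-bromo-3,6-dimethoxyphenyl)-3-methylbuta-1,3-diene
Conditions: n-BuLi, THF–HMPA, −78 °C to rt
Reagents that add atoms: none
Why: Horner–Wadsworth–Emmons olefination with the lithiated allylic phosphonate reacts at its α-carbon and gives the (E)-diene.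

Step 8
Reactants: 7 silyl-protected methoxyquinone; 12 (E)-aryl diene
Product: 13 endo cycloadduct, cis-fused 8-(2-bromo-3,6-dimethoxyphenyl)-8a-[(2Z)-4-(tert-butyldimethylsilyloxy)-3-methylbut-2-en-1-yl]-2-methoxy-6-methyl-4a,5,8,8a-tetrahydronaphthalene-1,4-dione (aryl cis to both ring carbonyl carbons, trans to the side chain and to H-4a; absolute configuration as in the SMILES)
Conditions: TiCl2(Oi-Pr)2 and (4R,5R)-2,2-dimethyl-α,α,α',α'-tetraphenyl-1,3-dioxolane-4,5-dimethanol ((R,R)-TADDOL), 30 mol % each, 4 Å MS, toluene–CH2Cl2, −60 to −20 °C
Reagents that add atoms: none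
Why: In this chiral-Lewis-acid-promoted quinone Diels–Alder reaction, tetravalent titanium is chelated by the C1 carbonyl and the neighbouring methoxy oxygen, which activates only the alkyl-substituted C2=C3 bond (the other is a vinylogous ester) and directs the nucleophilic CH2 terminus of the diene to the unsubstituted C3, while the endo rule places the aryl group cis to the ring carbonyl carbons and the C2-symmetric diolate blocks one quinone face, so the quaternary carbon, the ring-fusion CH and the benzylic CH are set together.

Step 9
Reactants: 13 endo cycloadduct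
Product: 15 cis-fused 8-(2-bromo-3,6-dimethoxyphenyl)-8a-[(2Z)-4-(tert-butyldimethylsilyloxy)-3-methylbut-2-en-1-yl]-6-methyl-2,3,4a,5,8,8a-hexahydronaphthalene-1,4-dione, via saturated methoxy diketone 14 (not isolated)
Conditions: SmI2 (5 equiv), THF–MeOH, −78 to 0 °C
Reagents that add atoms: none
Why: Single-electron reduction first saturates the electron-poor enedione to 14 and then cleaves its α-methoxy ketone through the ketyl (reductive α-deoxygenation), which removes the directing group, while the aryl bromide, silyl ether, isolated alkenes and the three stereocentres are left untouched in the absence of HMPA.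

Step 10
Reactants: 15 bromoaryl 1,4-diketone
Product: 16 bridged tetracyclic diketone silyl ether (C4a now bonded to the former C–Br carbon: a dimethoxybenzobicyclo[3.2.1]octadiene fused to a cyclohexane-1,4-dione, side chain on the one-carbon bridge syn to the alkene bridge)
Conditions: Pd2(dba)3 (5 mol %), P(t-Bu)3 (12 mol %), NaOt-Bu (1.5 equiv), toluene, 80 °C
Reagents that add atoms: none
Why: In this palladium-catalysed intramolecular α-arylation of a ketone enolate (Buchwald–Hartwig type), after oxidative addition of zerovalent palladium into C–Br the aryl group reaches only the ring-fusion α-carbon (six-membered palladacycle, five-membered ring on reductive elimination) and only from the face on which it already sits, so the benzylic stereocentre sets the second quaternary centre and any epimerisation of the ring-fusion CH is funnelled into one product.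

Step 11
Reactants: 16 bridged diketone silyl ether
Product: 17 bridged diketone (Z)-allylic alcohol
Conditions: HF·pyridine, THF, 0 °C to rt
Reagents that add atoms: none
Why: Fluoride-driven cleavage of the primary silyl ether under mildly acidic conditions frees the allylic alcohol and leaves the ketones, aryl methyl ethers and alkenes untouched.

Step 12
Reactants: 17 bridged diketone (Z)-allylic alcohol
Product: 20 O,O'-dimethyl ether of the target (pentacyclic bicyclo[3.2.1]octane-3,8-dione with exo isopropenyl group), via cyclic hemiketal 18 (not isolated), via cyclic allyl vinyl ether 19 (not isolated)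
Conditions: PPTS (20 mol %), mesitylene (0.01 M), Dean–Stark trap charged with 4 Å MS, 165 °C, argon
Reagents that add atoms: none
Why: PPTS adds the primary allylic alcohol reversibly to the ketone that flanks the quaternary carbon (hemiketal 18) and dehydrates it towards its only α-CH2, which feeds a small stationary amount of allyl vinyl ether 19 that is drained irreversibly by a concerted [3,3]-sigmatropic shift (O–CH2 breaks, =CH bonds to the enol ether β-carbon, C=O and C(Me)=CH2 appear). The closest known reaction types are the Claisen rearrangement of allyl vinyl ethers made in situ from ketones or ketals and allylic alcohols, and the alicyclic, ring-contracting Claisen rearrangement of unsaturated lactone ketene acetals. The seven-membered ring (O, OCH2, C(Me)=, =CH, CH2, quaternary C, C–O) expels O, CH2 and C(Me) and takes in the enol carbon, so it contracts by two atoms to the cyclopentanone; the closure is pericyclic and suprafacial on both components through a chair-like transition state shaped like a bicyclo[3.2.1]octane, and thus avoids the stereoelectronically poor 5-(enolendo) alkylation of the enolate. The new bridgehead CH can only arise on the enol ether face that carries the CH2 tether of the quaternary carbon, and the isopropenyl-bearing CH is fixed because C(Me)=CH2 is still held through CH2···O to the carbonyl oxygen in the transition state, which puts it exo (syn to the bridging C=O) with H endo, as in the target. The step needs selection between two ketones, one direction of enolisation and a ring-compatible alkene: the tether reaches the near ketone in a seven-membered ring but the far one only in an eight-membered ring, the quaternary carbon leaves a single α-CH2, and the (Z)-geometry comes from step 2.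

Step 13
Reactants: 20 O,O'-dimethyl ether of the target
Product: 22 target CNP0287617.1, via bridged quinone 21 (not isolated)
Conditions: (NH4)2Ce(NO3)6 (2.5 equiv), MeCN–H2O, 0 °C; then aq. Na2S2O4, EtOAc, rt
Reagents that add atoms: water, O
Why: Oxidative demethylation of the 1,4-dimethoxyarene by tetravalent cerium gives quinone 21, whose bridgehead benzylic positions cannot tautomerise to a quinone methide, and dithionite reduces it in the same flask to the hydroquinone without touching ketones, alkenes or any stereocentre.

Compound list
1 | 2-allyl-6-methoxyphenol | C=CCc1cccc(OC)c1O | starting material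
2 | methacryloyl chloride | C=C(C)C(=O)Cl | starting material
3 | 2-allyl-6-methoxyphenyl methacrylate | C=CCc1cccc(OC)c1OC(=O)C(C)=C | intermediate
4 | 9-methoxy-3-methyl-1-benzoxepin-2(5H)-one | COc1cccc2c1OC(=O)C(C)=CC2 | intermediate
5 | 2-[(2Z)-4-hydroxy-3-methylbut-2-en-1-yl]-6-methoxyphenol | COc1cccc(C/C=C(/C)CO)c1O | intermediate
6 | 2-[(2Z)-4-hydroxy-3-methylbut-2-en-1-yl]-6-methoxy-1,4-benzoquinone | COC1=CC(=O)C=C(C/C=C(/C)CO)C1=O | intermediate
7 | 2-[(2Z)-4-(tert-butyldimethylsilyloxy)-3-methylbut-2-en-1-yl]-6-methoxy-1,4-benzoquinone | COC1=CC(=O)C=C(C/C=C(/C)CO[Si](C)(C)C(C)(C)C)C1=O | intermediate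
8 | 2-bromo-1,4-dimethoxybenzene | COc1ccc(OC)c(Br)c1 | starting material
9 | 2-bromo-3,6-dimethoxyphenyllithium | [Li]c1c(Br)c(OC)ccc1OC | intermediate
10 | 2-bromo-3,6-dimethoxybenzaldehyde | O=Cc1c(Br)c(OC)ccc1OC | intermediate
11 | diethyl (2-methylallyl)phosphonate | C=C(C)CP(=O)(OCC)OCC | starting material
12 | (E)-1-(2-bromo-3,6-dimethoxyphenyl)-3-methylbuta-1,3-diene | C=C(C)/C=C/c1c(Br)c(OC)ccc1OC | intermediate
13 | endo Diels–Alder adduct (2-methoxy enedione, cis-fused, aryl cis to the carbonyl carbons) | CC(C)(C)[Si](C)(C)OC/C(C)=C\C[C@@]23C(=O)C(OC)=CC(=O)[C@@H]2CC(C)=C[C@@H]3c1c(OC)ccc(OC)c1Br | intermediate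
14 | saturated 2-methoxy 1,4-diketone (methoxy-bearing carbon undefined) | CC(C)(C)[Si](C)(C)OC/C(C)=C\C[C@@]23C(=O)C(OC)CC(=O)[C@@H]2CC(C)=C[C@@H]3c1c(OC)ccc(OC)c1Br | intermediate
15 | cis-fused bromoaryl 1,4-diketone | CC(C)(C)[Si](C)(C)OC/C(C)=C\C[C@@]23C(=O)CCC(=O)[C@@H]2CC(C)=C[C@@H]3c1c(OC)ccc(OC)c1Br | intermediate
16 | bridged tetracyclic diketone silyl ether | CC(C)(C)[Si](C)(C)OC/C(C)=C\C[C@@]23C(=O)CCC(=O)[C@@]21CC(C)=C[C@@H]3c2c(OC)ccc(OC)c21 | intermediate
17 | bridged tetracyclic diketone (Z)-allylic alcohol | OC/C(C)=C\C[C@@]23C(=O)CCC(=O)[C@@]21CC(C)=C[C@@H]3c2c(OC)ccc(OC)c21 | intermediate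
18 | seven-membered cyclic hemiketal (hemiketal carbon undefined) | CC1=CC[C@@]23C(O)(CCC(=O)[C@@]24CC(C)=C[C@@H]3c2c(OC)ccc(OC)c24)OC1 | intermediate
19 | seven-membered cyclic allyl vinyl ether (tetrahydrooxepine fused to the cyclohexenone ring) | CC1=CC[C@@]23C(=CCC(=O)[C@@]24CC(C)=C[C@@H]3c2c(OC)ccc(OC)c24)OC1 | intermediate
20 | O,O'-dimethyl ether of the target | C=C(C)[C@H]1C[C@@]23C(=O)[C@@H]1CC(=O)[C@@]21CC(C)=C[C@@H]3c2c(OC)ccc(OC)c21 | intermediate
21 | bridged para-quinone | C=C(C)[C@H]1C[C@@]23C(=O)[C@@H]1CC(=O)[C@@]21CC(C)=C[C@@H]3C2=C1C(=O)C=CC2=O | intermediate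
22 | CNP0287617.1 | C=C(C)[C@H]1C[C@@]23C(=O)[C@@H]1CC(=O)[C@@]21CC(C)=C[C@@H]3c2c(O)ccc(O)c21 | target

Total step count: 13. Longest linear sequence: 11 (steps 1–5 and 8–13).

Steps most likely to fail

Step 12. The hemiketal and oxocarbenium equilibria at the neopentyl ketone may lie too far on the open side. Acid-induced ionisation of the allylic alcohol or alkene migration could then overtake enol ether formation. The fallback sets out from 17 and builds the enol ether stepwise under aprotic conditions. Me3SiCl and imidazole give the trimethylsilyl ether F1. Me3SiOTf (cat.) with MeOSiMe3 in CH2Cl2 at −78 °C closes the cyclic mixed methyl ketal F2 by aprotic ketalisation. Me3SiOTf and i-Pr2NEt then eliminate methanol as its silyl ether. This comes back to the route at the now isolated 19, which is heated without acid (toluene, sealed tube, 170 °C) to give 20.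

Step 8. The di-ortho-substituted aryl group may slow the cycloaddition. A stepwise cationic pathway may erode the endo selectivity, and the facial selectivity may be poor. The fallback sets out from 7 and 12 and gives up asymmetric catalysis. An uncatalysed cycloaddition under high pressure (12 kbar, CH2Cl2, rt) has the same intrinsic regiochemistry, because the methoxy group deactivates the C4 carbonyl. It gives 13 together with the mirror-image cycloadduct F3. The two are separated by preparative supercritical-fluid chromatography on a polysaccharide chiral stationary phase, and the route is rejoined at 13.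

Step 10. Oxidative addition at the hindered bromide may be slow. A 6-exo Heck insertion into the side-chain alkene or hydrodebromination could then compete with enolate arylation. The fallback sets out from 15 and replaces the metal-catalysed coupling by a photostimulated radical-chain SRN1 cyclisation of the potassium enolate (KOt-Bu, DMSO, 350 nm light). The aryl radical is captured by the same ring-fusion enolate carbon, and the route is rejoined at 16. New compounds on this way: none F0.

Further compounds
F1 | step 12 | trimethylsilyl ether of 17 | C[Si](C)(C)OC/C(C)=C\C[C@@]23C(=O)CCC(=O)[C@@]21CC(C)=C[C@@H]3c2c(OC)ccc(OC)c21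
F2 | step 12 | seven-membered cyclic mixed methyl ketal | CC1=CC[C@@]23C(CCC(=O)[C@@]24CC(C)=C[C@@H]3c2c(OC)ccc(OC)c24)(OC)OC1
F3 | step 8 | mirror-image cycloadduct (enantiomer of 13) | CC(C)(C)[Si](C)(C)OC/C(C)=C\C[C@]23C(=O)C(OC)=CC(=O)[C@H]2CC(C)=C[C@H]3c1c(OC)ccc(OC)c1Br
F0 | step 10 | none | none
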